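**Assumptions:** The target has no stereocentres or stereogenic alkenes, so it is achiral and "single enantiomer" simply means the compound as drawn. The side chain is read from the SMILES as n‑nonadecyl (C19), and the target is drawn as its 2‑hydroxy‑1,4‑quinone tautomer.

## Retrosynthetic overview

1. Target ⇒ 2,5‑dihydroxy‑3‑nonadecyl‑1,4‑benzoquinone, by regioselective O‑methylation of the unhindered vinylogous acid.
2. That ⇒ C2h‑symmetric 2,5‑dihydroxy‑1,4‑benzoquinone plus a nonadecyl radical from arachidic acid (C20 − CO2 = C19). This symmetry‑breaking radical C–H alkylation is the key step.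
3. 2,5‑Dihydroxy‑1,4‑benzoquinone ⇒ hydroquinone, by dearomatising oxidation with alkaline H2O2.
4. No ring is formed: the only ring is the hydroquinone carbocycle, carried through all steps.

## Route

**Step 1**
Reactants: 1, hydroquinone (benzene‑1,4‑diol)
Product: 2, 2,5‑dihydroxy‑1,4‑benzoquinone
Conditions: 30% H2O2, 50% aq NaOH, 45–50 °C; then conc. HCl, 0 °C, filter
Reagents that add atoms: hydrogen peroxide, OO (source of the two new ring oxygens)
Why: Dearomatising oxidation of the hydroquinone dianion to the quinone, followed by two rounds of conjugate addition of HOO⁻/HO⁻ and re‑oxidation, is a classical preparative‑scale route to this symmetric dihydroxyquinone, which precipitates on acidification.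

**Step 2 (key step)**
Reactants: 2, 2,5‑dihydroxy‑1,4‑benzoquinone (2.5 equiv); 3, arachidic acid (icosanoic acid, 1.0 equiv)
Product: 4, 2,5‑dihydroxy‑3‑nonadecyl‑1,4‑benzoquinone
Conditions: AgNO3 (0.3 equiv), (NH4)2S2O8 (2 equiv, slow addition as aq solution), MeCN/H2O 2:1, 80 °C, 3 h; filter off excess 2, recrystallise from EtOH
Reagents that add atoms: arachidic acid (3), CCCCCCCCCCCCCCCCCCCC(=O)O (delivers C19H39; the carboxyl carbon is lost as CO2)
Why: This is a Kochi–Anderson/Jacobsen–Torssell decarboxylative radical alkylation, in which Ag(II) oxidises the carboxylate to the nucleophilic nonadecyl radical, which adds to one of the two equivalent quinone C–H positions and is re‑oxidised to the quinone, the same hydroxyquinone C–H alkylation known with acyl‑peroxide‑derived radicals; excess 2 limits the second alkylation at C6.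

**Step 3**
Reactants: 4, 2,5‑dihydroxy‑3‑nonadecyl‑1,4‑benzoquinone
Product: 5, Irisoquin‑C (2‑hydroxy‑5‑methoxy‑3‑nonadecyl‑1,4‑benzoquinone)
Conditions: MeOH/CHCl3 3:1, conc. H2SO4 (cat.), 50 °C, stop at the mono‑ether (TLC); recrystallise
Reagents that add atoms: methanol, CO
Why: Acid‑catalysed vinylogous Fischer esterification (addition–elimination of MeOH at the β‑carbon of the hydroxy‑enone) occurs at C5, which is flanked by C–H, rather than at C2, where the adjacent nonadecyl chain hinders attack and would force the methoxy out of conjugation, so the C5 ether is both the kinetic and the thermodynamic product.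

## Compound list

1 | hydroquinone | Oc1ccc(O)cc1 | starting material
2 | 2,5‑dihydroxy‑1,4‑benzoquinone | O=C1C=C(O)C(=O)C=C1O | intermediate
3 | arachidic (icosanoic) acid | CCCCCCCCCCCCCCCCCCCC(=O)O | starting material
4 | 2,5‑dihydroxy‑3‑nonadecyl‑1,4‑benzoquinone | CCCCCCCCCCCCCCCCCCCC1=C(O)C(=O)C=C(O)C1=O | intermediate
5 | Irisoquin‑C (2‑hydroxy‑5‑methoxy‑3‑nonadecyl‑1,4‑benzoquinone) | CCCCCCCCCCCCCCCCCCCC1=C(O)C(=O)C=C(OC)C1=O | target

## Summary

Total step count: 3.
Longest linear sequence: 3 (arachidic acid enters at step 2).

Steps most likely to fail, with fallbacks: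

1. **Step 2.** Risks are inefficient generation of a primary radical from a waxy, poorly soluble acid, and mono‑ versus bis‑alkylation. Fallback: switch from radical to ionic C–C bond formation by three‑component reductive alkylation of 2 with nonadecanal and Hantzsch ester under L‑proline catalysis (Knoevenagel condensation, then conjugate hydride transfer), which gives 4 directly.
2. **Step 3.** Risks are over‑methylation to the dimethyl ether or imperfect regioselectivity. Fallback: methylate exhaustively to 2,5‑dimethoxy‑3‑nonadecyl‑1,4‑benzoquinone (Me2SO4, K2CO3, acetone), then selectively hydrolyse the hindered methoxy next to the alkyl chain with 70% HClO4 in dioxane.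
3. **Step 1.** Risks are over‑oxidation and ring cleavage in the exothermic alkaline peroxide reaction. Fallback: change the symmetric platform to 2,5‑dimethoxy‑1,4‑benzoquinone (from p‑benzoquinone, MeOH, ZnCl2), run the same decarboxylative radical alkylation on it, and finish with the selective HClO4 mono‑demethylation instead of a methylation.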